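**Retrosynthetic overview**
- The ring B prenyl group is disconnected last, as a Stille coupling of an aryl bromide, so no acid-sensitive or hydrogenation-sensitive prenyl is carried through the route.
- The saturated chroman and the propanone chain come from one hydrogenation of a bromo chromeno-chalcone (chromene C3=C4 and enone C=C together).
- The chalcone comes from a protecting-group-free Claisen–Schmidt condensation of a 6-acetyl-5,7-dihydroxychromene with 5-bromoisovanillin, itself made by selective 4-O-methylation of 3-bromo-4,5-dihydroxybenzaldehyde.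
- Key step: the mirror-symmetric feedstock 2,4,6-trihydroxyacetophenone is desymmetrised by 4-O-propargylation and a dearomatising propargyl-Claisen cascade. The two ortho carbons are equivalent, and the ether oxygen ends up in the pyran ring, para to the acyl group.
- Ring order: rings A and B are bought as aromatics; the pyran ring is the only ring formed (step 2) and is saturated in step 4.

Assumption: the target has no stereocentre and no stereogenic double bond, so it is achiral and "single enantiomer" is taken to mean the single structure drawn. The E enone of the chalcone and two transient racemic centres are the only stereo-elements on the way, and all are removed.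

**Step 1**
Reactants: 1 3-bromo-4,5-dihydroxybenzaldehyde
Product: 2 3-bromo-5-hydroxy-4-methoxybenzaldehyde
Conditions: MeI (1.05 equiv), Li2CO3 (1.2 equiv), DMF, 40 °C, 16 h
Reagents that add atoms: iodomethane (MeI), CI
Why: Regioselective Williamson O-methylation, because the 4-OH (para to the formyl group, ortho to bromine) is much the more acidic, so Li2CO3 forms only that phenoxide and the 5-OH stays free.

**Step 2 (key step)**
Reactants: 3 2,4,6-trihydroxyacetophenone
Product: 6 1-(5,7-dihydroxy-2,2-dimethyl-2H-chromen-6-yl)ethan-1-one, via propargyl ether 4 (not isolated), via allenyl cyclohexadienone 5 (not isolated)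
Conditions: 3-chloro-3-methylbut-1-yne (1.1 equiv), K2CO3 (1.2 equiv), KI (0.1 equiv), CuI (2 mol %), acetone, 56 °C, 6 h; filter, evaporate; then xylenes, 140 °C, 3 h
Reagents that add atoms: 3-chloro-3-methylbut-1-yne, CC(C)(Cl)C#C
Why: The non-chelated, most acidic 4-OH is O-alkylated (CuI-assisted propargylic substitution), and on heating the ether undergoes an aromatic propargyl Claisen rearrangement to either of the two symmetry-equivalent ortho carbons, giving the dearomatised allenyl dienone, which rearomatises and closes by 1,5-hydrogen shift and oxa-6π electrocyclisation so that the original ether oxygen becomes the pyran oxygen para to the acetyl group.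

**Step 3**
Reactants: 6 1-(5,7-dihydroxy-2,2-dimethyl-2H-chromen-6-yl)ethan-1-one, 2 3-bromo-5-hydroxy-4-methoxybenzaldehyde
Product: 8 (2E)-3-(3-bromo-5-hydroxy-4-methoxyphenyl)-1-(5,7-dihydroxy-2,2-dimethyl-2H-chromen-6-yl)prop-2-en-1-one, via aldol adduct 7 (not isolated)
Conditions: KOH (50% aq., 12 equiv), EtOH, 0 °C to rt, 48 h, N2; then cold 1 M HCl to pH 4
Reagents that add atoms: none
Why: Claisen–Schmidt aldol condensation, in which the methyl ketone enolate adds to the non-enolisable aldehyde (its phenoxide is meta to the formyl group and does not deactivate it) and E1cB loss of water gives the thermodynamically preferred E enone.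

**Step 4**
Reactants: 8 (2E)-3-(3-bromo-5-hydroxy-4-methoxyphenyl)-1-(5,7-dihydroxy-2,2-dimethyl-2H-chromen-6-yl)prop-2-en-1-one
Product: 9 3-(3-bromo-5-hydroxy-4-methoxyphenyl)-1-(5,7-dihydroxy-2,2-dimethyl-3,4-dihydro-2H-chromen-6-yl)propan-1-one
Conditions: H2 (1 atm), 10% Pd/C, Ph2S (1 mol %), EtOAc, rt, 16 h
Reagents that add atoms: none
Why: Chemoselective heterogeneous catalytic hydrogenation, in which sulfide-moderated Pd/C saturates the enone C=C and the chromene C3=C4 in one operation while the aryl bromide and the chelated aryl ketone are left intact; no stereocentre is created.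

**Step 5**
Reactants: 9 3-(3-bromo-5-hydroxy-4-methoxyphenyl)-1-(5,7-dihydroxy-2,2-dimethyl-3,4-dihydro-2H-chromen-6-yl)propan-1-one
Product: 10 1-(5,7-dihydroxy-2,2-dimethyl-3,4-dihydro-2H-chromen-6-yl)-3-[3-hydroxy-4-methoxy-5-(3-methylbut-2-en-1-yl)phenyl]propan-1-one (CNP0408176.0)
Conditions: tributyl(3-methylbut-2-en-1-yl)stannane (1.5 equiv), Pd(PPh3)4 (10 mol %), DMF, 95 °C, 12 h
Reagents that add atoms: tributyl(3-methylbut-2-en-1-yl)stannane, CCCC[Sn](CCCC)(CCCC)CC=C(C)C
Why: Stille cross-coupling, in which the aryl bromide adds oxidatively to zerovalent palladium, the prenyl group is transmetalated from tin and reductive elimination at the less hindered allyl terminus gives the linear prenyl arene under neutral conditions that tolerate the free phenols and the ketone.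

**Compound list**
1 | 3-bromo-4,5-dihydroxybenzaldehyde | O=Cc1cc(O)c(O)c(Br)c1 | starting material
2 | 3-bromo-5-hydroxy-4-methoxybenzaldehyde | COc1c(O)cc(C=O)cc1Br | intermediate
3 | 2,4,6-trihydroxyacetophenone | CC(=O)c1c(O)cc(O)cc1O | starting material
4 | 1-{2,6-dihydroxy-4-[(2-methylbut-3-yn-2-yl)oxy]phenyl}ethan-1-one (propargyl ether, not isolated) | CC(=O)c1c(O)cc(OC(C)(C)C#C)cc1O | intermediate
5 | 4-acetyl-3,5-dihydroxy-6-(3-methylbuta-1,2-dien-1-yl)cyclohexa-2,4-dien-1-one (racemic, not isolated) | CC(=O)C1=C(O)C(C=C=C(C)C)C(=O)C=C1O | intermediate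
6 | 1-(5,7-dihydroxy-2,2-dimethyl-2H-chromen-6-yl)ethan-1-one | CC(=O)c1c(O)cc2c(c1O)C=CC(C)(C)O2 | intermediate
7 | 3-(3-bromo-5-hydroxy-4-methoxyphenyl)-1-(5,7-dihydroxy-2,2-dimethyl-2H-chromen-6-yl)-3-hydroxypropan-1-one (racemic aldol adduct, not isolated) | COc1c(O)cc(C(O)CC(=O)c2c(O)cc3c(c2O)C=CC(C)(C)O3)cc1Br | intermediate
8 | (2E)-3-(3-bromo-5-hydroxy-4-methoxyphenyl)-1-(5,7-dihydroxy-2,2-dimethyl-2H-chromen-6-yl)prop-2-en-1-one | COc1c(O)cc(/C=C/C(=O)c2c(O)cc3c(c2O)C=CC(C)(C)O3)cc1Br | intermediate
9 | 3-(3-bromo-5-hydroxy-4-methoxyphenyl)-1-(5,7-dihydroxy-2,2-dimethyl-3,4-dihydro-2H-chromen-6-yl)propan-1-one | COc1c(O)cc(CCC(=O)c2c(O)cc3c(c2O)CCC(C)(C)O3)cc1Br | intermediate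
10 | 1-(5,7-dihydroxy-2,2-dimethyl-3,4-dihydro-2H-chromen-6-yl)-3-[3-hydroxy-4-methoxy-5-(3-methylbut-2-en-1-yl)phenyl]propan-1-one | COc1c(O)cc(CCC(=O)c2c(O)cc3c(c2O)CCC(C)(C)O3)cc1CC=C(C)C | target

**Totals**
Total step count: 5. Longest linear sequence: 4 steps (1 → 2 → 8 → 9 → 10, or 3 → 6 → 8 → 9 → 10).

**Steps most likely to fail, with fallbacks**

Step 2 is the first risk. The mono-O-alkylation of a triphenol can be unselective (bis-ether, C-alkylation), and part of the cascade may close through an ortho hydroxyl to give the 8-acetyl chromene. The fallback sets out from 3 and comes back at 9. BF3·OEt2-catalysed Friedel–Crafts prenylation and cycloetherification of 3 with 2-methylbut-3-en-2-ol in dioxane at rt gives the saturated chroman ketone 1-(5,7-dihydroxy-2,2-dimethyl-3,4-dihydro-2H-chromen-6-yl)ethan-1-one F1, separated by chromatography from its 8-acetyl isomer. Claisen–Schmidt condensation of F1 with 2 under the step 3 conditions gives (2E)-3-(3-bromo-5-hydroxy-4-methoxyphenyl)-1-(5,7-dihydroxy-2,2-dimethyl-3,4-dihydro-2H-chromen-6-yl)prop-2-en-1-one F2. Hydrogenation as in step 4, with only the enone to reduce, then gives 9.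

Step 3 is the second risk. The polyphenoxide ketone is a sluggish aldol donor, and the 2',6'-dihydroxychalcone can close to the isomeric flavanone on acidification. The fallback avoids enolate chemistry, sets out from 2 and comes back at 9. Knoevenagel–Doebner condensation of 2 with malonic acid (pyridine, piperidine, 90 °C) gives (2E)-3-(3-bromo-5-hydroxy-4-methoxyphenyl)prop-2-enoic acid F3. Hydrogenation over Pd/C with Ph2S gives 3-(3-bromo-5-hydroxy-4-methoxyphenyl)propanoic acid F4. BF3·OEt2-mediated Friedel–Crafts acylation (80 °C) of 2,2-dimethyl-3,4-dihydro-2H-chromene-5,7-diol F5 with F4 then gives 9, after separation from the 8-acyl isomer. F5 is made from phloroglucinol and 2-methylbut-3-en-2-ol with BF3·OEt2 in dioxane.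

Step 5 is the third risk. The bromide is electron-rich and ortho-substituted, three free phenols may slow the catalyst or protodestannylate the reagent, and some branched (1,1-dimethylallyl) product may form. The fallback moves the prenylation to the start, sets out from 2 and ends at 10. Stille coupling of 2 with the same stannane and Pd(PPh3)4 in DMF gives 3-hydroxy-4-methoxy-5-(3-methylbut-2-en-1-yl)benzaldehyde F6. Claisen–Schmidt condensation of F6 with 6 gives (2E)-1-(5,7-dihydroxy-2,2-dimethyl-2H-chromen-6-yl)-3-[3-hydroxy-4-methoxy-5-(3-methylbut-2-en-1-yl)phenyl]prop-2-en-1-one F7. Homogeneous hydrogenation with RhCl(PPh3)3 and H2 (THF/t-BuOH, rt) reduces the enone and the cis-disubstituted chromene alkene much faster than the trisubstituted prenyl alkene and gives 10.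

**Further compounds**
F1 | step 2 | 1-(5,7-dihydroxy-2,2-dimethyl-3,4-dihydro-2H-chromen-6-yl)ethan-1-one | CC(=O)c1c(O)cc2c(c1O)CCC(C)(C)O2
F2 | step 2 | (2E)-3-(3-bromo-5-hydroxy-4-methoxyphenyl)-1-(5,7-dihydroxy-2,2-dimethyl-3,4-dihydro-2H-chromen-6-yl)prop-2-en-1-one | COc1c(O)cc(/C=C/C(=O)c2c(O)cc3c(c2O)CCC(C)(C)O3)cc1Br
F3 | step 3 | (2E)-3-(3-bromo-5-hydroxy-4-methoxyphenyl)prop-2-enoic acid | COc1c(O)cc(/C=C/C(=O)O)cc1Br
F4 | step 3 | 3-(3-bromo-5-hydroxy-4-methoxyphenyl)propanoic acid | COc1c(O)cc(CCC(=O)O)cc1Br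
F5 | step 3 | 2,2-dimethyl-3,4-dihydro-2H-chromene-5,7-diol | CC1(C)CCc2c(O)cc(O)cc2O1
F6 | step 5 | 3-hydroxy-4-methoxy-5-(3-methylbut-2-en-1-yl)benzaldehyde | COc1c(O)cc(C=O)cc1CC=C(C)C
F7 | step 5 | (2E)-1-(5,7-dihydroxy-2,2-dimethyl-2H-chromen-6-yl)-3-[3-hydroxy-4-methoxy-5-(3-methylbut-2-en-1-yl)phenyl]prop-2-en-1-one | COc1c(O)cc(/C=C/C(=O)c2c(O)cc3c(c2O)C=CC(C)(C)O3)cc1CC=C(C)C
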